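I wanted the Z in the flask at 15 h, and the charge of E that leaves most of it.

in all of them: Q 0.465 M

| charge | X | E | remark | time |
|---|---|---|---|---|
| Friday's | 0.062 M | 0.046 M | run made earlier |  |
| Monday's | 0.14 M | 0.046 M | run made earlier |  |
| flask | 0.093 M | 0.0460 M |  | 15 h |

| run | time / h | Z / % | X / % |
|---|---|---|---|
| Friday's | 1.50 | 4.9 | 95.3 |
| Friday's | 4.00 | 11.2 | 88.4 |
| Friday's | 8.00 | 19.9 | 79.7 |
| Friday's | 12.0 | 26.7 | 72.8 |
| Monday's | 1.00 | 2.9 | 97.0 |
| Monday's | 2.00 | 5.5 | 94.4 |
| Monday's | 5.00 | 12.1 | 88.1 |
| Monday's | 12.0 | 20.8 | 78.7 |

(readings scatter by 0.3 percentage points)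

- equivalents of E to X, everything else as given, that leave most Z at 15 h
- the amount of Z then, in percent of the X charged
- the amount of Z with the amounts as given

Taking X and E as lost mole for mole, I read a rate constant of 0.725 L mol⁻¹ h⁻¹ from Friday's last reading and 0.714 L mol⁻¹ h⁻¹ from Monday's. That constant times the charged E and the time I called the exposure, 0.500: the lifetimes X passes if E stays at its charge, a pseudo-first-order count, which read 39.3% of the X turned to Z in the flask. I tested it on the runs: at 12.0 h both had an exposure of 0.400, which reads 33.0%, yet Friday's showed 26.7% and Monday's, with more X, 20.8%, so one number was not enough. E, the limiting reagent at 0.495 equivalents in the flask, runs down, so I folded the equivalents into a mole balance, and the same exposure then gave 28.1% of the X turned over.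

The forecast put Z in the flask a little below my turnover, at 27.2%, and the best charge at 3.3 equiv with 76% of Z, and it warned: “This extrapolates beyond the tested E range”.

The flask as charged gave 27.1% of Z, and the best charge of E, 2.93 equiv, left 71.4% of Z.

    X + E → Q + Z (k = 0.720 L mol⁻¹ h⁻¹)
    Z + E ⇌ Q + D (K = 41.0, k = 0.110 L mol⁻¹ h⁻¹)

Part of what held the flask there was E running down, acting together with the time allowed: with E held at its charge, Z at 15 h was 37.6%, beside the 39.3% of turnover that the exposure of 0.500 read, while the flask as charged, left until 150 h, held 45.1% of Z. With the other charges and the time held, the Z of the flask at 15 h moved by 5 points at the nearest amounts of E, 0.0364 M and 0.0564 M. On the neighbour with 0.11 M of E, the exposure was 1.20 and the balance gave 56.8% of the X turned over; the computed neighbour held 44.0% of X at 15 h, with 52.2% of Z and 3.78% of D.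

The data were generated by integration with made-up constants; noise was put on by code.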